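**Retrosynthetic overview**

1. Feature: ring B (C5–C10, labdane numbering) holds all three stereocentres, C5, C10 (methyl C20) and C9 (chain C11–C16), next to C8, whose exocyclic methylene C17 can come from a ketone. Ring B is therefore the cyclohexene of a [4+2] between a C5=C6–C7=C8 1-silyloxydiene and a C9=C10 enal (formyl carbon C11), joined through the ring A carbons C1–C4.
2. Endgame: C15 acid ⇐ 2-(trimethylsilyl)ethyl ester; C8=C17 ⇐ C8 ketone ⇐ C8 silyl ether; C12–C13 ⇐ B-alkyl Suzuki coupling of a C11=C12 vinyl group (from the formyl group) with an (E)-enol triflate that already carries C13–C16 and the isobutyrate.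
3. Key disconnection: C5–C10 and C8–C9 by a catalytic enantioselective intramolecular Diels–Alder reaction of the acyclic silyloxytrienal 14. Rings A and B form together in this step; no ring exists before it and none is formed after it.
4. Trienal 14: enal ⇐ allylic alcohol; silyl dienol ether ⇐ enal from a two-carbon Wittig extension; quaternary C4 ⇐ copper-catalysed conjugate addition of a C6 Grignard reagent to 3-methylbut-2-enal; (E)-C9=C10 with its methyl ⇐ methylalumination–hydroxymethylation of 5-chloropent-1-yne.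

Key step: step 8

Assumption: the sense of induction in step 8 is taken from the usual binding model of enals on diphenylprolinol-derived oxazaborolidinium ions (formyl C–H···O contact, attack on the face turned away from the catalyst framework), which for the (S)-catalyst exposes the C9 Re face needed for 10R; if a first run shows the opposite sense, the (R)-catalyst is used with no other change.

**Route**

Step 1
Reactants: 1 5-chloropent-1-yne
Product: 4 (2E)-6-chloro-3-methylhex-2-en-1-ol, via alkenyldimethylalane 2 (not isolated), via lithium alkenylalanate 3 (not isolated)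
Conditions: AlMe3 (2 equiv), Cp2ZrCl2 (0.25 equiv), CH2Cl2, 0 °C → rt; evaporate; n-BuLi, THF–hexane, −78 °C; (CH2O)n, −78 °C → rt; aq. HCl
Reagents that add atoms: trimethylaluminium C[Al](C)C; paraformaldehyde (as formaldehyde) C=O
Why: Zirconium-catalysed methylalumination of the terminal alkyne (Negishi carboalumination) is a syn addition that puts methyl on the internal and aluminium on the terminal carbon, so hydroxymethylation of the alanate with retention should give the (E)-allylic alcohol, the primary chloride being inert to AlMe3.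

Step 2
Reactants: 4 (2E)-6-chloro-3-methylhex-2-en-1-ol; 5 3-methylbut-2-enal
Product: 8 (7E)-9-hydroxy-3,3,7-trimethylnon-7-enal, via magnesium alkoxide Grignard reagent 6 (not isolated), via bis(trimethylsilyl) adduct 7 (not isolated)
Conditions: i-PrMgCl (1.0 equiv), THF, 0 °C; Mg, BrCH2CH2Br (cat.), THF, 65 °C; then CuBr·SMe2 (10 mol%), Me3SiCl (3 equiv), HMPA, 5, THF, −78 → −30 °C; 1 M HCl, THF, 0 °C
Reagents that add atoms: none
Why: The alkoxide-protected Grignard reagent 6 should add to the β,β-disubstituted enal in a copper-catalysed, Me3SiCl-accelerated conjugate addition (trapped as silyl enol ether 7), creating the quaternary carbon that becomes C4, and dilute acid then releases both the aldehyde and the alcohol.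

Step 3
Reactants: 8 (7E)-9-hydroxy-3,3,7-trimethylnon-7-enal; 9 (triphenylphosphoranylidene)acetaldehyde
Product: 10 (2E,9E)-11-hydroxy-5,5,9-trimethylundeca-2,9-dienal
Conditions: 9 (1.1 equiv), toluene, 80 °C
Reagents that add atoms: none
Why: The stabilised ylide reacts with the unconjugated aldehyde in an (E)-selective Wittig reaction, and the free alcohol does not interfere.

Step 4
Reactants: 10 (2E,9E)-11-hydroxy-5,5,9-trimethylundeca-2,9-dienal
Product: 11 (2E,9E)-3,7,7-trimethyl-11-oxoundeca-2,9-dien-1-yl acetate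
Conditions: Ac2O, pyridine, DMAP (cat.), CH2Cl2, 0 °C → rt
Reagents that add atoms: acetic anhydride CC(=O)OC(C)=O
Why: DMAP-catalysed acylation masks the allylic alcohol as an ester that tolerates a silyl triflate and can later be removed by hydride without touching a silyl enol ether.

Step 5
Reactants: 11 (2E,9E)-3,7,7-trimethyl-11-oxoundeca-2,9-dien-1-yl acetate
Product: 12 (2E,8E,10E)-11-[(tert-butyldimethylsilyl)oxy]-3,7,7-trimethylundeca-2,8,10-trien-1-yl acetate
Conditions: t-BuMe2SiOTf (1.3 equiv), Et3N (2 equiv), Et2O, −20 → 0 °C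
Reagents that add atoms: tert-butyldimethylsilyl trifluoromethanesulfonate CC(C)(C)[Si](C)(C)OS(=O)(=O)C(F)(F)F
Why: Soft enolisation of the enal (O-silylation, then γ-deprotonation by Et3N) gives the 1-silyloxy-1,3-diene; the s-trans enal leads to the (10E)-enol ether, and the quaternary carbon on the γ-CH2 has to point away from the vinyl unit, so the new C8=C9 bond (chain locants) is expected to be (E).

Step 6
Reactants: 12 (2E,8E,10E)-11-[(tert-butyldimethylsilyl)oxy]-3,7,7-trimethylundeca-2,8,10-trien-1-yl acetate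
Product: 13 (2E,8E,10E)-11-[(tert-butyldimethylsilyl)oxy]-3,7,7-trimethylundeca-2,8,10-trien-1-ol
Conditions: i-Bu2AlH (2.2 equiv), CH2Cl2, −78 °C; aq. potassium sodium tartrate
Reagents that add atoms: none
Why: Reductive ester cleavage with i-Bu2AlH at −78 °C removes the acetate under conditions in which the silyl dienol ether and the alkenes are inert, which methanolysis would not guarantee.

Step 7
Reactants: 13 (2E,8E,10E)-11-[(tert-butyldimethylsilyl)oxy]-3,7,7-trimethylundeca-2,8,10-trien-1-ol
Product: 14 (2E,8E,10E)-11-[(tert-butyldimethylsilyl)oxy]-3,7,7-trimethylundeca-2,8,10-trienal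
Conditions: MnO2 (activated, 20 equiv), NaHCO3 (solid), CH2Cl2, rt
Reagents that add atoms: none
Why: MnO2 oxidises only the allylic alcohol (allylic oxidation) without acid or base, so the (2E)-enal should form without isomerisation and with the silyl dienol ether intact.

Step 8
Reactants: 14 (2E,8E,10E)-11-[(tert-butyldimethylsilyl)oxy]-3,7,7-trimethylundeca-2,8,10-trienal
Product: 15 (1S,2R,4aR,8aR)-2-[(tert-butyldimethylsilyl)oxy]-5,5,8a-trimethyl-1,2,4a,5,6,7,8,8a-octahydronaphthalene-1-carbaldehyde (labdane locants 5R,8R,9S,10R)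
Conditions: (S)-1-(2-methylphenyl)-3,3-diphenyltetrahydro-1H,3H-pyrrolo[1,2-c][1,3,2]oxazaborole (20 mol%) premixed with HNTf2 (17 mol%), CH2Cl2, −25 °C; then 14, CH2Cl2, −78 → −20 °C; Et3N quench
Reagents that add atoms: none
Why: Proposed new method: the cationic boron Lewis acid binds the aldehyde and lowers the LUMO of the (2E)-enal, whose β-carbon C10 pairs with C5, the diene terminus of largest HOMO coefficient in the 1-silyloxydiene, in a concerted asynchronous [4+2] cycloaddition (C5–C10 leading, C8–C9 following); the closest known reaction type is the chiral oxazaborolidinium-catalysed type 1 intramolecular Diels–Alder reaction of 2,7,9-decatrienals to trans-decalins, not yet shown for a β,β-disubstituted enal that creates an angular quaternary carbon. Ring A (C10, C1–C4, C5) closes as the six-membered ring spanned by the four-carbon tether when C5–C10 forms, helped by the C4 gem-dimethyl group, and ring B closes as the cyclohexene of the cycloaddition when C8–C9 forms. C10 is set by the catalyst, which screens one enantioface of the bound s-trans enal; C9 follows from suprafacial addition to the (E)-enal (formyl cis to the C10 methyl); C5 follows from the endo transition state with the tether anti, which with the (E)-C5=C6 bond gives the trans ring fusion; C8 follows from the (E)-enol ether (silyloxy cis to formyl). The step needs enantiofacial control, secured by the chiral catalyst, endo over exo selectivity, secured by the Lewis-acid-bound formyl group and the chair-like tether, and cycloaddition over silyl transfer, secured by the bulky silyl group and the low temperature.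

Step 9
Reactants: 15 cycloadduct
Product: 16 (1S,2R,4aR,8aR)-2-[(tert-butyldimethylsilyl)oxy]-5,5,8a-trimethyldecahydronaphthalene-1-carbaldehyde
Conditions: H2 (1 atm), 10% Pd/C, EtOAc, rt
Reagents that add atoms: none
Why: Heterogeneous catalytic hydrogenation saturates the only alkene, C6=C7, creates no stereocentre, and under neutral conditions leaves the equatorial formyl group at C9 in place.

Step 10
Reactants: 16 saturated aldehyde
Product: 17 tert-butyl{[(1S,2R,4aR,8aR)-1-ethenyl-5,5,8a-trimethyldecahydronaphthalen-2-yl]oxy}dimethylsilane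
Conditions: Ph3PCH3Br, KN(SiMe3)2, THF, 0 °C; then 16, −78 → 0 °C
Reagents that add atoms: methyltriphenylphosphonium bromide C[P+](c1ccccc1)(c1ccccc1)c1ccccc1.[Br-]
Why: Wittig methylenation with the non-stabilised ylide should be faster than enolisation of the hindered aldehyde, so C9 keeps its configuration and the β-silyloxy group is not eliminated.

Step 11
Reactants: 18 ethyl 4-chloro-3-oxobutanoate; 19 2-methylpropanoic acid
Product: 20 ethyl 4-(2-methylpropanoyloxy)-3-oxobutanoate
Conditions: 19 (3 equiv), KHCO3 (1.2 equiv), NaI (10 mol%), DMF, 40 °C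
Reagents that add atoms: none
Why: SN2 displacement of the activated α-chloroketone chloride by isobutyrate (iodide catalysis) in a carboxylic acid buffer, which keeps the β-keto ester from enolising and condensing with itself.

Step 12
Reactants: 20 ethyl 4-(2-methylpropanoyloxy)-3-oxobutanoate
Product: 21 2-(trimethylsilyl)ethyl 4-(2-methylpropanoyloxy)-3-oxobutanoate
Conditions: Me3SiCH2CH2OH (1.5 equiv), toluene, 110 °C, EtOH removed over 4 Å molecular sieves
Reagents that add atoms: 2-(trimethylsilyl)ethanol C[Si](C)(C)CCO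
Why: β-Keto esters exchange their alkoxy group on heating through the acylketene (thermal transesterification), whereas the isobutyrate, a simple ester, does not exchange without a catalyst.

Step 13
Reactants: 21 2-(trimethylsilyl)ethyl 4-(2-methylpropanoyloxy)-3-oxobutanoate
Product: 22 2-(trimethylsilyl)ethyl (2E)-4-(2-methylpropanoyloxy)-3-[(trifluoromethanesulfonyl)oxy]but-2-enoate
Conditions: Tf2O (1.5 equiv), aq. Me4NOH (25%), hexanes–toluene, 5 °C, 10 min, vigorous stirring
Reagents that add atoms: trifluoromethanesulfonic anhydride O=S(=O)(OS(=O)(=O)C(F)(F)F)C(F)(F)F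
Why: O-Triflation of the non-chelated tetramethylammonium enolate, in which the two carbonyl dipoles are opposed, should give the (E)-enol triflate (triflate trans to the ester carbonyl), whereas lithium chelation would give the (Z)-isomer; the short cold biphasic contact spares the isobutyrate.

Step 14
Reactants: 17 vinyl decalin; 22 (E)-enol triflate
Product: 24 2-(trimethylsilyl)ethyl (2Z)-3-{2-[(1S,2R,4aR,8aR)-2-[(tert-butyldimethylsilyl)oxy]-5,5,8a-trimethyldecahydronaphthalen-1-yl]ethyl}-4-(2-methylpropanoyloxy)but-2-enoate, via B-alkyl-9-borabicyclononane 23 (not isolated)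
Conditions: 9-BBN (1.5 equiv), THF, 0 °C → rt; then aq. K3PO4 (3 M), 22, Pd(dppf)Cl2 (5 mol%), AsPh3 (10 mol%), DMF, rt
Reagents that add atoms: none
Why: 9-BBN hydroborates the monosubstituted C11=C12 alkene at the terminal carbon, and the B-alkyl Suzuki–Miyaura coupling replaces the triflate with retention of geometry, which fixes C16 cis to the ester across C13=C14 (the descriptor changes from E to Z only because the priorities change).

Step 15
Reactants: 24 coupled silyl ether
Product: 25 2-(trimethylsilyl)ethyl (2Z)-3-{2-[(1S,2R,4aR,8aR)-2-hydroxy-5,5,8a-trimethyldecahydronaphthalen-1-yl]ethyl}-4-(2-methylpropanoyloxy)but-2-enoate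
Conditions: HF·pyridine, THF, 0 °C → rt
Reagents that add atoms: none
Why: Acidic fluoride desilylation removes the secondary silyl ether, while the 2-(trimethylsilyl)ethyl ester (which needs naked fluoride), the isobutyrate and the enoate should stay.

Step 16
Reactants: 25 C8 alcohol
Product: 26 2-(trimethylsilyl)ethyl (2Z)-4-(2-methylpropanoyloxy)-3-{2-[(1S,4aR,8aR)-5,5,8a-trimethyl-2-oxodecahydronaphthalen-1-yl]ethyl}but-2-enoate
Conditions: Dess–Martin periodinane, NaHCO3, CH2Cl2, rt
Reagents that add atoms: none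
Why: Buffered Dess–Martin oxidation gives the C8 ketone without acid or base strong enough to epimerise C9, whose equatorial side chain is in any case the stable arrangement.

Step 17
Reactants: 26 C8 ketone
Product: 27 2-(trimethylsilyl)ethyl (2Z)-4-(2-methylpropanoyloxy)-3-{2-[(1R,4aR,8aR)-5,5,8a-trimethyl-2-methylidenedecahydronaphthalen-1-yl]ethyl}but-2-enoate
Conditions: Zn, CH2Br2, TiCl4 (reagent preformed in THF, −40 → 5 °C); then 26, CH2Cl2, 0 °C → rt
Reagents that add atoms: dibromomethane BrCBr
Why: The Takai–Lombardo reagent methylenates ketones but not esters and is not basic, so the hindered, enolisable C8 ketone should give the exocyclic C8=C17 alkene without epimerisation at C9.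

Step 18
Reactants: 27 2-(trimethylsilyl)ethyl ester
Product: 28 (2Z)-4-(2-methylpropanoyloxy)-3-{2-[(1R,4aR,8aR)-5,5,8a-trimethyl-2-methylidenedecahydronaphthalen-1-yl]ethyl}but-2-enoic acid (target)
Conditions: tris(dimethylamino)sulfonium difluorotrimethylsilicate (2 equiv), DMF, 0 °C → rt; 0.1 M HCl work-up, 0 °C
Reagents that add atoms: none
Why: Fluoride attacks silicon and fragments the 2-(trimethylsilyl)ethyl ester into carboxylate, ethene and Me3SiF (fluoride-induced β-elimination) under non-hydrolytic conditions, so the isobutyrate, the (Z)-alkene and the exocyclic methylene should survive.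

**Compound list**

1 | 5-chloropent-1-yne | C#CCCCCl | starting material
2 | (E)-(5-chloro-2-methylpent-1-en-1-yl)dimethylalane | C[Al](C)/C=C(\C)CCCCl | intermediate (not isolated)
3 | lithium butyl[(E)-5-chloro-2-methylpent-1-en-1-yl]dimethylalanate | [Li+].CCCC[Al-](C)(C)/C=C(\C)CCCCl | intermediate (not isolated)
4 | (2E)-6-chloro-3-methylhex-2-en-1-ol | OC/C=C(\C)CCCCl | intermediate
5 | 3-methylbut-2-enal | CC(C)=CC=O | starting material
6 | chloromagnesium (2E)-6-(chloromagnesio)-3-methylhex-2-en-1-olate | Cl[Mg]CCC/C(C)=C/CO[Mg]Cl | intermediate (not isolated)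
7 | trimethyl{[(7E)-3,3,7-trimethyl-9-(trimethylsilyloxy)nona-1,7-dien-1-yl]oxy}silane (enol ether geometry not defined) | C[Si](C)(C)OC=CC(C)(C)CCC/C(C)=C/CO[Si](C)(C)C | intermediate (not isolated)
8 | (7E)-9-hydroxy-3,3,7-trimethylnon-7-enal | O=CCC(C)(C)CCC/C(C)=C/CO | intermediate
9 | (triphenylphosphoranylidene)acetaldehyde | O=CC=P(c1ccccc1)(c1ccccc1)c1ccccc1 | starting material
10 | (2E,9E)-11-hydroxy-5,5,9-trimethylundeca-2,9-dienal | O=C/C=C/CC(C)(C)CCC/C(C)=C/CO | intermediate
11 | (2E,9E)-3,7,7-trimethyl-11-oxoundeca-2,9-dien-1-yl acetate | CC(=O)OC/C=C(\C)CCCC(C)(C)C/C=C/C=O | intermediate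
12 | (2E,8E,10E)-11-[(tert-butyldimethylsilyl)oxy]-3,7,7-trimethylundeca-2,8,10-trien-1-yl acetate | CC(=O)OC/C=C(\C)CCCC(C)(C)/C=C/C=C/O[Si](C)(C)C(C)(C)C | intermediate
13 | (2E,8E,10E)-11-[(tert-butyldimethylsilyl)oxy]-3,7,7-trimethylundeca-2,8,10-trien-1-ol | OC/C=C(\C)CCCC(C)(C)/C=C/C=C/O[Si](C)(C)C(C)(C)C | intermediate
14 | (2E,8E,10E)-11-[(tert-butyldimethylsilyl)oxy]-3,7,7-trimethylundeca-2,8,10-trienal | O=C/C=C(\C)CCCC(C)(C)/C=C/C=C/O[Si](C)(C)C(C)(C)C | intermediate (key-step precursor)
15 | (1S,2R,4aR,8aR)-2-[(tert-butyldimethylsilyl)oxy]-5,5,8a-trimethyl-1,2,4a,5,6,7,8,8a-octahydronaphthalene-1-carbaldehyde | O=C[C@@H]1[C@H](O[Si](C)(C)C(C)(C)C)C=C[C@@H]2C(C)(C)CCC[C@@]12C | intermediate (key-step product)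
16 | (1S,2R,4aR,8aR)-2-[(tert-butyldimethylsilyl)oxy]-5,5,8a-trimethyldecahydronaphthalene-1-carbaldehyde | O=C[C@@H]1[C@H](O[Si](C)(C)C(C)(C)C)CC[C@@H]2C(C)(C)CCC[C@@]12C | intermediate
17 | tert-butyl{[(1S,2R,4aR,8aR)-1-ethenyl-5,5,8a-trimethyldecahydronaphthalen-2-yl]oxy}dimethylsilane | C=C[C@@H]1[C@H](O[Si](C)(C)C(C)(C)C)CC[C@@H]2C(C)(C)CCC[C@@]12C | intermediate
18 | ethyl 4-chloro-3-oxobutanoate | CCOC(=O)CC(=O)CCl | starting material
19 | 2-methylpropanoic acid | CC(C)C(=O)O | starting material
20 | ethyl 4-(2-methylpropanoyloxy)-3-oxobutanoate | CCOC(=O)CC(=O)COC(=O)C(C)C | intermediate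
21 | 2-(trimethylsilyl)ethyl 4-(2-methylpropanoyloxy)-3-oxobutanoate | C[Si](C)(C)CCOC(=O)CC(=O)COC(=O)C(C)C | intermediate
22 | 2-(trimethylsilyl)ethyl (2E)-4-(2-methylpropanoyloxy)-3-[(trifluoromethanesulfonyl)oxy]but-2-enoate | CC(C)C(=O)OC/C(OS(=O)(=O)C(F)(F)F)=C\C(=O)OCC[Si](C)(C)C | intermediate
23 | 9-{2-[(1S,2R,4aR,8aR)-2-[(tert-butyldimethylsilyl)oxy]-5,5,8a-trimethyldecahydronaphthalen-1-yl]ethyl}-9-borabicyclo[3.3.1]nonane | C1CC2CCCC(C1)B2CC[C@@H]3[C@H](O[Si](C)(C)C(C)(C)C)CC[C@@H]4C(C)(C)CCC[C@@]34C | intermediate (not isolated)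
24 | 2-(trimethylsilyl)ethyl (2Z)-3-{2-[(1S,2R,4aR,8aR)-2-[(tert-butyldimethylsilyl)oxy]-5,5,8a-trimethyldecahydronaphthalen-1-yl]ethyl}-4-(2-methylpropanoyloxy)but-2-enoate | CC(C)C(=O)OC/C(=C\C(=O)OCC[Si](C)(C)C)CC[C@@H]1[C@H](O[Si](C)(C)C(C)(C)C)CC[C@@H]2C(C)(C)CCC[C@@]12C | intermediate
25 | 2-(trimethylsilyl)ethyl (2Z)-3-{2-[(1S,2R,4aR,8aR)-2-hydroxy-5,5,8a-trimethyldecahydronaphthalen-1-yl]ethyl}-4-(2-methylpropanoyloxy)but-2-enoate | CC(C)C(=O)OC/C(=C\C(=O)OCC[Si](C)(C)C)CC[C@@H]1[C@H](O)CC[C@@H]2C(C)(C)CCC[C@@]12C | intermediate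
26 | 2-(trimethylsilyl)ethyl (2Z)-4-(2-methylpropanoyloxy)-3-{2-[(1S,4aR,8aR)-5,5,8a-trimethyl-2-oxodecahydronaphthalen-1-yl]ethyl}but-2-enoate | CC(C)C(=O)OC/C(=C\C(=O)OCC[Si](C)(C)C)CC[C@@H]1C(=O)CC[C@@H]2C(C)(C)CCC[C@@]12C | intermediate
27 | 2-(trimethylsilyl)ethyl (2Z)-4-(2-methylpropanoyloxy)-3-{2-[(1R,4aR,8aR)-5,5,8a-trimethyl-2-methylidenedecahydronaphthalen-1-yl]ethyl}but-2-enoate | CC(C)C(=O)OC/C(=C\C(=O)OCC[Si](C)(C)C)CC[C@@H]1C(=C)CC[C@@H]2C(C)(C)CCC[C@@]12C | intermediate
28 | (2Z)-4-(2-methylpropanoyloxy)-3-{2-[(1R,4aR,8aR)-5,5,8a-trimethyl-2-methylidenedecahydronaphthalen-1-yl]ethyl}but-2-enoic acid | C=C1CC[C@@H]2C(C)(C)CCC[C@@]2(C)[C@@H]1CC/C(=C/C(=O)O)COC(=O)C(C)C | target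

**Step count**

Total: 18 steps. Longest linear sequence: 15 steps (steps 1–10 and 14–18); steps 11–13 make the side-chain triflate 22.

**Steps most likely to fail**

Step 8. Bond formation at the fully substituted C10 may be slower than protodesilylation or silyl transfer from the dienol ether to the activated aldehyde, and the enantiofacial discrimination may be poor for a β,β-disubstituted enal. The fallback gives up catalyst control and resolves instead. It sets out from 14: heating in toluene (160 °C, sealed tube, 2,6-di-tert-butyl-4-methylphenol), the known thermal type 1 intramolecular Diels–Alder reaction of decatrienes with trisubstituted carbonyl-activated dienophiles, should give the racemic cycloadduct F1. Hydrogenation as in step 9 gives the racemic saturated aldehyde F2. Condensation with (1S,2S)-N,N'-dimethyl-1,2-diphenylethane-1,2-diamine (Et2O, 4 Å molecular sieves) gives two diastereomeric imidazolidines, of which the one derived from the (9S,10R) aldehyde, the aminal F3, is separated by chromatography. Mild hydrolysis (dilute aq. HCl, Et2O, 0 °C) returns the route at 16.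

Step 2. Addition of the Grignard reagent to the aldehyde carbonyl, or enolisation of 5, may compete with conjugate addition at the fully substituted β-carbon. The fallback replaces the enal by a doubly activated acceptor. It sets out from 4, through the same reagent 6: addition to 2,2-dimethyl-5-(propan-2-ylidene)-1,3-dioxane-4,6-dione (THF, −20 °C), a reliable way to quaternary carbons, should give the Meldrum's acid adduct F4. Decarboxylative ethanolysis (EtOH, pyridine, reflux) gives the ethyl ester F5, and partial reduction with i-Bu2AlH (2.2 equiv, CH2Cl2, −78 °C) returns the route at 8.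

Step 14. Transmetalation of the alkylborane under the mild base that the esters require may be slow, leaving time for zerovalent palladium to ionise the allylic isobutyrate or for loss of acyloxy from the alkenylpalladium intermediate. The fallback avoids palladium and base. It sets out from 17: hydroboration with 9-BBN and oxidation (NaOH, H2O2) gives the primary alcohol F6, and I2, PPh3 and imidazole give the iodide F7. Iodine–lithium exchange (t-BuLi, Et2O, −78 °C) and MgBr2·OEt2 give the alkylmagnesium bromide F8, which is coupled with 22 under Fe(acac)3 catalysis (5 mol%, THF–NMP, −30 °C), a known stereoretentive coupling of enol triflates of β-keto esters that tolerates esters, to return the route at 24.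

**Further compounds**

F1 | step 8 | racemic cycloadduct (15 and its enantiomer) | O=C[C@@H]1[C@H](O[Si](C)(C)C(C)(C)C)C=C[C@@H]2C(C)(C)CCC[C@@]12C.O=C[C@H]1[C@@H](O[Si](C)(C)C(C)(C)C)C=C[C@H]2C(C)(C)CCC[C@]12C
F2 | step 8 | racemic saturated aldehyde (16 and its enantiomer) | O=C[C@@H]1[C@H](O[Si](C)(C)C(C)(C)C)CC[C@@H]2C(C)(C)CCC[C@@]12C.O=C[C@H]1[C@@H](O[Si](C)(C)C(C)(C)C)CC[C@H]2C(C)(C)CCC[C@]12C
F3 | step 8 | (4S,5S)-2-[(1R,2R,4aR,8aR)-2-[(tert-butyldimethylsilyl)oxy]-5,5,8a-trimethyldecahydronaphthalen-1-yl]-1,3-dimethyl-4,5-diphenylimidazolidine | C1(N(C)[C@@H](c2ccccc2)[C@H](c2ccccc2)N1C)[C@@H]3[C@H](O[Si](C)(C)C(C)(C)C)CC[C@@H]4C(C)(C)CCC[C@@]34C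
F4 | step 2 | 5-[(6E)-8-hydroxy-2,6-dimethyloct-6-en-2-yl]-2,2-dimethyl-1,3-dioxane-4,6-dione | CC1(C)OC(=O)C(C(C)(C)CCC/C(C)=C/CO)C(=O)O1
F5 | step 2 | ethyl (7E)-9-hydroxy-3,3,7-trimethylnon-7-enoate | CCOC(=O)CC(C)(C)CCC/C(C)=C/CO
F6 | step 14 | 2-[(1S,2R,4aR,8aR)-2-[(tert-butyldimethylsilyl)oxy]-5,5,8a-trimethyldecahydronaphthalen-1-yl]ethan-1-ol | OCC[C@@H]1[C@H](O[Si](C)(C)C(C)(C)C)CC[C@@H]2C(C)(C)CCC[C@@]12C
F7 | step 14 | tert-butyl{[(1S,2R,4aR,8aR)-1-(2-iodoethyl)-5,5,8a-trimethyldecahydronaphthalen-2-yl]oxy}dimethylsilane | ICC[C@@H]1[C@H](O[Si](C)(C)C(C)(C)C)CC[C@@H]2C(C)(C)CCC[C@@]12C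
F8 | step 14 | bromo{2-[(1S,2R,4aR,8aR)-2-[(tert-butyldimethylsilyl)oxy]-5,5,8a-trimethyldecahydronaphthalen-1-yl]ethyl}magnesium | Br[Mg]CC[C@@H]1[C@H](O[Si](C)(C)C(C)(C)C)CC[C@@H]2C(C)(C)CCC[C@@]12C
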